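The plan rests on cutting the C4–C5 bond of the ten-membered carbocycle (C1–C10). The feature exploited is that the C5 carbinol sits directly on C4, the ester-bearing carbon of the cis C3=C4 ring olefin. This is the pattern left when a vinyl metal adds to an aldehyde. A Nozaki–Hiyama–Kishi cyclisation of seco compound 19 makes this bond, closes the cyclodecene and creates C5 in one operation, and its product is the target. Compound 19 already carries the trans C7/C8 α-methylene-γ-lactone, the O6 isovalerate, the C10 methyl group, the C5 aldehyde and a (Z)-α-iodo enoate. It comes from two three-step fragments joined by a stereospecific allylboration–lactonisation.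

Key step: step 12

**Remarks on the chemistry**
- **Numbering.** C1–C10 is the carbocycle: C3=C4 olefin, CO2Me on C4, OH on C5, isovalerate on O6, methyl on C10. The lactone is C7–C11(=C13)–C12(=O)–O–C8.
- **Structure check.** The target SMILES reads 5S,6S,7S,8R,10S. H7 and H8 are trans, and O5 and O6 are syn along C4–C7. C3=C4 is E by CIP but cis within the ring (C2 and C5 on one side), which corresponds to the Z descriptor of iodide 19.
- **Order of events.** The vinyl iodide is built on the citronellol fragment before the lactone exists, so ozone never meets the exocyclic methylene.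
- **Choice of boron.** The fragments are joined through boron because zinc, indium or chromium would attack the C–I bond. γ-Substituted 2-(halomethyl)enoates under Barbier conditions also usually favour cis lactones.
- **Assumption.** Compounds 1 and 7 are bought as single enantiomers, and 1 is used fresh.

**Step 1**
Reactants: 1 (R)-glyceraldehyde acetonide
Product: 2 (4S)-4-(2,2-dibromoethenyl)-2,2-dimethyl-1,3-dioxolane
Conditions: CBr4, PPh3, CH2Cl2, 0 °C
Reagents that add atoms: carbon tetrabromide, BrC(Br)(Br)Br
Why: The first stage of the Corey–Fuchs sequence (dibromoolefination by Ph3P=CBr2 made in the flask) is neutral, so the acetonide and the α-stereocentre (future C6) are untouched while the future C11 is brought in.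

**Step 2**
Reactants: 2 (4S)-4-(2,2-dibromoethenyl)-2,2-dimethyl-1,3-dioxolane
Product: 4 methyl 3-[(4S)-2,2-dimethyl-1,3-dioxolan-4-yl]prop-2-ynoate, via lithium acetylide 3 (not isolated)
Conditions: nBuLi (2.1 equiv), THF, −78 °C; ClCO2Me, −78 to 0 °C
Reagents that add atoms: methyl chloroformate, COC(=O)Cl
Why: The second stage of the Corey–Fuchs sequence (bromine–lithium exchange and elimination) gives the acetylide, whose C-acylation installs C12 at a temperature at which C6 is not deprotonated.

**Step 3**
Reactants: 4 methyl 3-[(4S)-2,2-dimethyl-1,3-dioxolan-4-yl]prop-2-ynoate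
Product: 6 methyl (2Z)-3-[(4S)-2,2-dimethyl-1,3-dioxolan-4-yl]-2-[(4,4,5,5-tetramethyl-1,3,2-dioxaborolan-2-yl)methyl]prop-2-enoate (dioxolane cis to CO2Me), via alkenylalane 5 (not isolated)
Conditions: iBu2AlH, HMPA, THF, 0 °C; ICH2Bpin, 0 °C to rt
Reagents that add atoms: 2-(iodomethyl)-4,4,5,5-tetramethyl-1,3,2-dioxaborolane, ICB1OC(C)(C)C(C)(C)O1
Why: Conjugate syn-hydroalumination of the ynoate puts H on C7 and Al on C11 on the same side, and the alkenylalane then binds to boron and shifts to the CH2 carbon with loss of iodide (Matteson-type 1,2-migration) with retention, so the dioxolane ends trans to CH2B, the geometry that a closed transition state translates into a trans lactone.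

**Step 4**
Reactants: 7 (S)-citronellol
Product: 9 (4S)-6-hydroxy-4-methylhexanal, via ozonide 8 (not isolated)
Conditions: O3, CH2Cl2, −78 °C; PPh3, −78 °C to rt
Reagents that add atoms: ozone, [O-][O+]=O
Why: Ozonolysis with reductive work-up cleaves the only C=C bond and stops at the aldehyde, the future C10 stereocentre is remote from the reaction, and the alcohol end keeps the two chain termini distinct without protecting groups.

**Step 5**
Reactants: 9 (4S)-6-hydroxy-4-methylhexanal
Product: 10 methyl (2Z,6S)-8-hydroxy-2-iodo-6-methyloct-2-enoate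
Conditions: Ph3P=CHCO2Me, NIS, CH2Cl2, −20 °C, dark; then 9, −20 °C to rt
Reagents that add atoms: methyl (triphenylphosphoranylidene)acetate, COC(=O)C=P(c1ccccc1)(c1ccccc1)c1ccccc1; N-iodosuccinimide, O=C1CCC(=O)N1I
Why: Wittig olefination with the stabilised iodo ylide places the alkyl chain trans to CO2Me and therefore cis to iodine, which should give mainly the (Z)-α-iodo enoate, and the primary alcohol is a spectator.

**Step 6**
Reactants: 10 methyl (2Z,6S)-8-hydroxy-2-iodo-6-methyloct-2-enoate
Product: 11 methyl (2Z,6S)-2-iodo-6-methyl-8-oxooct-2-enoate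
Conditions: Dess–Martin periodinane, CH2Cl2, 0 °C to rt
Reagents that add atoms: none
Why: Dess–Martin oxidation converts the primary alcohol into the C8 aldehyde under neutral conditions that leave the vinyl iodide and the enoate alone.

**Step 7**
Reactants: 6 allylboronate; 11 methyl (2Z,6S)-2-iodo-6-methyl-8-oxooct-2-enoate
Product: 13 methyl (2Z,6S)-7-{(2R,3S)-3-[(4S)-2,2-dimethyl-1,3-dioxolan-4-yl]-4-methylidene-5-oxooxolan-2-yl}-2-iodo-6-methylhept-2-enoate (6S,7S,8R,10S), via pinacol borate 12 (not isolated)
Conditions: Sc(OTf)3 (10 mol %), toluene, 0 °C to rt; then p-TsOH (cat.), rt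
Reagents that add atoms: none
Why: This is a Lewis-acid-accelerated allylboration through a closed Zimmerman–Traxler chair followed by lactonisation of the borate, in which the CH2B-trans geometry of 6 and an equatorial aldehyde chain give the C7/C8 anti adduct and hence the trans lactone, while 1,3-allylic strain with the cis CO2Me holds C6–H in the olefin plane so that the aldehyde should reach C7 anti to the C6–C5 bond (best σ-donor anti, alkoxy outside), which sets 7S and 8R without disturbing the C–I bond.

**Step 8**
Reactants: 13 lactone acetonide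
Product: 14 methyl (2Z,6S)-7-{(2R,3R)-3-[(1S)-1,2-dihydroxyethyl]-4-methylidene-5-oxooxolan-2-yl}-2-iodo-6-methylhept-2-enoate (same spatial arrangement; the C7 descriptor changes by CIP ranking only)
Conditions: AcOH/H2O (4:1), 40 °C
Reagents that add atoms: none
Why: Acid-catalysed acetal hydrolysis frees O5 and O6 without breaking a bond to C6, and the lactone should stay on O8 because a ring on O6 would hold its two substituents cis and a ring on O5 would be six-membered.

**Step 9**
Reactants: 14 diol
Product: 15 methyl (2Z,6S)-7-{(2R,3R)-3-[(1S)-1-hydroxy-2-(triethylsilyloxy)ethyl]-4-methylidene-5-oxooxolan-2-yl}-2-iodo-6-methylhept-2-enoate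
Conditions: Et3SiCl (1.05 equiv), imidazole, CH2Cl2, −40 °C
Reagents that add atoms: chlorotriethylsilane, CC[Si](Cl)(CC)CC
Why: In this sterically controlled silylation the primary O5 hydroxyl reacts much faster than the secondary O6 hydroxyl next to the branched C7, and the low temperature keeps imidazole from adding to the exocyclic enoate.

**Step 10**
Reactants: 15 triethylsilyl ether; 16 isovaleryl chloride
Product: 17 methyl (2Z,6S)-2-iodo-6-methyl-7-{(2R,3S)-4-methylidene-3-[(1S)-1-(3-methylbutanoyloxy)-2-(triethylsilyloxy)ethyl]-5-oxooxolan-2-yl}hept-2-enoate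
Conditions: pyridine, DMAP (cat.), CH2Cl2, 0 °C to rt
Reagents that add atoms: isovaleryl chloride 16, CC(C)CC(=O)Cl
Why: DMAP-catalysed esterification acylates the only free hydroxyl, and C6 keeps its configuration because no bond to the stereocentre is broken.

**Step 11**
Reactants: 17 isovalerate triethylsilyl ether
Product: 19 seco iodo-enoate aldehyde methyl (2Z,6S)-2-iodo-6-methyl-7-{(2R,3S)-4-methylidene-3-[(1S)-1-(3-methylbutanoyloxy)-2-oxoethyl]-5-oxooxolan-2-yl}hept-2-enoate, via alkoxysulfonium chloride 18 (not isolated)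
Conditions: (COCl)2, DMSO, CH2Cl2, −78 to −40 °C; iPr2NEt, −78 to −20 °C
Reagents that add atoms: none
Why: This is a Swern oxidation run directly on the primary triethylsilyl ether, in which chlorodimethylsulfonium chloride replaces silicon on O5 and the hindered amine collapses 18 to the aldehyde, so a free C5 hydroxyl never sits beside the C6 ester (no 1,2-acyl shift) and the short cold contact with base spares C6.

**Step 12**
Reactants: 19 seco iodo-enoate aldehyde
Product: 22 target CNP0544142.1 (5S,6S,7S,8R,10S), via vinylchromium 20 (not isolated), via chromium alkoxide 21 (not isolated)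
Conditions: CrCl2 (15 equiv), NiCl2 (1 mol % of the CrCl2), degassed DMSO, 2 mM, 19 added by syringe pump, rt, dark; work-up with pH 7 phosphate buffer and aqueous potassium sodium tartrate
Reagents that add atoms: none
Why: CrCl2 reduces NiCl2 to zerovalent nickel, which adds oxidatively to the C4–I bond without loss of geometry, exchange of nickel for trivalent chromium gives 20, and its C4–Cr bond adds across C5=O to give 21, which water converts into 22. The closest known reaction type is the nickel/chromium-mediated vinyl iodide–aldehyde (Nozaki–Hiyama–Kishi) macrocyclisation used for medium and large carbocycles. The ten-membered ring closes by a 10-exo-trig attack of C4 on C5, the bent (Z)-iodoalkene and the lactone ring (C6 and C9 branches trans) limit the freedom of the chain, and high dilution disfavours intermolecular coupling. The new C5 stereocentre is governed by the C6 acyloxy stereocentre inside the cyclic transition state: with C6–O anti to the forming bond, the tether that leaves from C7 should bring C4 in on the C7 side and not over H6 as an untethered reagent would, which exposes the carbonyl face that leads to the 5,6-syn (5S) carbinol. The step needs attack at the aldehyde only and retention of olefin geometry; the first is secured by the weakly basic carbon–chromium bond, which ignores the γ-lactone, the methyl ester, the isovalerate and the exocyclic enoate, and the second is usual for trisubstituted iodoalkenes. The inert chromium alkoxide and the neutral work-up should keep the isovalerate on O6, so no further step is needed.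

**Compound list**
1 | (R)-glyceraldehyde acetonide, (4R)-2,2-dimethyl-1,3-dioxolane-4-carbaldehyde | O=C[C@H]1COC(C)(C)O1 | starting material
2 | (4S)-4-(2,2-dibromoethenyl)-2,2-dimethyl-1,3-dioxolane | BrC(Br)=C[C@H]1COC(C)(C)O1 | intermediate
3 | lithium acetylide of (4S)-4-ethynyl-2,2-dimethyl-1,3-dioxolane | [Li]C#C[C@H]1COC(C)(C)O1 | intermediate
4 | methyl 3-[(4S)-2,2-dimethyl-1,3-dioxolan-4-yl]prop-2-ynoate | COC(=O)C#C[C@H]1COC(C)(C)O1 | intermediate
5 | alkenylalane, methyl 2-(diisobutylalumino)-3-[(4S)-dioxolanyl]prop-2-enoate (Al and H7 cis) | COC(=O)/C([Al](CC(C)C)CC(C)C)=C\[C@H]1COC(C)(C)O1 | intermediate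
6 | (2Z)-allylboronate, dioxolane cis to CO2Me and trans to CH2Bpin | COC(=O)/C(CB1OC(C)(C)C(C)(C)O1)=C\[C@H]1COC(C)(C)O1 | intermediate
7 | (S)-citronellol, (3S)-3,7-dimethyloct-6-en-1-ol | OCC[C@@H](C)CCC=C(C)C | starting material
8 | ozonide (1,2,4-trioxolane) of 7 | OCC[C@@H](C)CCC1OOC(C)(C)O1 | intermediate
9 | (4S)-6-hydroxy-4-methylhexanal | OCC[C@@H](C)CCC=O | intermediate
10 | methyl (2Z,6S)-8-hydroxy-2-iodo-6-methyloct-2-enoate | OCC[C@@H](C)CC/C=C(/C(=O)OC)I | intermediate
11 | methyl (2Z,6S)-2-iodo-6-methyl-8-oxooct-2-enoate | O=CC[C@@H](C)CC/C=C(/C(=O)OC)I | intermediate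
12 | open-chain O8 pinacol borate (6S,7S,8R,10S) | C=C(C(=O)OC)[C@H]([C@H]1COC(C)(C)O1)[C@H](OB1OC(C)(C)C(C)(C)O1)C[C@@H](C)CC/C=C(/C(=O)OC)I | intermediate
13 | trans lactone acetonide (6S,7S,8R,10S) | C=C1C(=O)O[C@H](C[C@@H](C)CC/C=C(/C(=O)OC)I)[C@H]1[C@H]2COC(C)(C)O2 | intermediate
14 | 5,6-diol (6S,7R,8R,10S by CIP, same spatial arrangement) | C=C1C(=O)O[C@H](C[C@@H](C)CC/C=C(/C(=O)OC)I)[C@H]1[C@H](O)CO | intermediate
15 | O5 triethylsilyl ether (6S,7R,8R,10S) | C=C1C(=O)O[C@H](C[C@@H](C)CC/C=C(/C(=O)OC)I)[C@H]1[C@H](O)CO[Si](CC)(CC)CC | intermediate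
16 | isovaleryl chloride, 3-methylbutanoyl chloride | CC(C)CC(=O)Cl | starting material
17 | O6 isovalerate O5 triethylsilyl ether (6S,7S,8R,10S) | C=C1C(=O)O[C@H](C[C@@H](C)CC/C=C(/C(=O)OC)I)[C@H]1[C@H](OC(=O)CC(C)C)CO[Si](CC)(CC)CC | intermediate
18 | O5 dimethylalkoxysulfonium chloride | C=C1C(=O)O[C@H](C[C@@H](C)CC/C=C(/C(=O)OC)I)[C@H]1[C@H](OC(=O)CC(C)C)CO[S+](C)C.[Cl-] | intermediate
19 | seco C4/C5 (Z)-iodo-enoate aldehyde (6S,7S,8R,10S) | C=C1C(=O)O[C@H](C[C@@H](C)CC/C=C(/C(=O)OC)I)[C@H]1[C@H](OC(=O)CC(C)C)C=O | intermediate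
20 | C4 vinylchromium dichloride | C=C1C(=O)O[C@H](C[C@@H](C)CC/C=C(/C(=O)OC)[Cr](Cl)Cl)[C@H]1[C@H](OC(=O)CC(C)C)C=O | intermediate
21 | O5 chromium alkoxide of the target | C=C1C(=O)O[C@@H]2C[C@@H](C)CC/C=C(/C(=O)OC)[C@H](O[Cr](Cl)Cl)[C@@H](OC(=O)CC(C)C)[C@@H]12 | intermediate
22 | CNP0544142.1 (5S,6S,7S,8R,10S; C3=C4 E by CIP, cis in the ring) | C=C1C(=O)O[C@@H]2C[C@@H](C)CC/C=C(/C(=O)OC)[C@H](O)[C@@H](OC(=O)CC(C)C)[C@@H]12 | target

**Step count**
- Total step count: 12.
- Longest linear sequence: 9 (steps 1–3 or 4–6, then 7–12).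

**Steps most likely to fail**

**Step 12.** C4 may add to the other face of the C5 carbonyl, so that the 5,6-anti carbinol prevails. Intermolecular coupling or protonation of the carbon–metal bond may also erode the ring closure.

**Step 7.** The aldehyde may approach C7 from the C5 flank of the dioxolane (anti to O6). That would invert C7 and C8 together relative to C6. The fallback sets out from aldehyde 11 and comes back at 17.

Commercial (S)-glyceraldehyde acetonide F1 is taken through the operations of steps 1 to 3, by way of dibromoolefin F2, lithium acetylide F3, ynoate F4 and alkenylalane F5. This gives the enantiomeric allylboronate F6. With that facial preference, F6 and 11 should give, by way of the borate F7, the 6-epimeric lactone acetonide F8 with C7 and C8 correct.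

Hydrolysis gives the 6-epimeric diol F9, and selective silylation gives the 6-epimeric triethylsilyl ether F10. A Mitsunobu esterification (isovaleric acid, preformed PPh3/DIAD betaine, toluene, 0 °C to rt) then inverts C6 and installs the isovalerate in one operation, giving 17.

**Step 3.** The olefin geometry may erode through the aluminium allenolate form, or capture by the boronate may be incomplete. The fallback sets out from 4 and comes back at 6.

Syn-hydrostannation catalysed by Pd(PPh3)4 (Bu3SnH, THF, 0 °C) gives the α-stannyl enoate F11, with tin on C11 and the dioxolane cis to CO2Me. Iodine in CH2Cl2 replaces tin with retention to give the (E)-α-iodo enoate F12.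

A Negishi coupling with IZnCH2Bpin (from ICH2Bpin and zinc dust) under Pd(PPh3)4 then gives 6. The geometry is carried throughout by isolable, configurationally stable alkenes.

**Further compounds**
F1 | step 7 | (S)-glyceraldehyde acetonide (bought) | O=C[C@@H]1COC(C)(C)O1
F2 | step 7 | (4R)-4-(2,2-dibromoethenyl)-2,2-dimethyl-1,3-dioxolane | BrC(Br)=C[C@@H]1COC(C)(C)O1
F3 | step 7 | lithium acetylide of (4R)-4-ethynyl-2,2-dimethyl-1,3-dioxolane | [Li]C#C[C@@H]1COC(C)(C)O1
F4 | step 7 | methyl 3-[(4R)-2,2-dimethyl-1,3-dioxolan-4-yl]prop-2-ynoate | COC(=O)C#C[C@@H]1COC(C)(C)O1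
F5 | step 7 | enantiomer of alkenylalane 5 | COC(=O)/C([Al](CC(C)C)CC(C)C)=C\[C@@H]1COC(C)(C)O1
F6 | step 7 | enantiomer of allylboronate 6 | COC(=O)/C(CB1OC(C)(C)C(C)(C)O1)=C\[C@@H]1COC(C)(C)O1
F7 | step 7 | 6-epimer of borate 12 | C=C(C(=O)OC)[C@H]([C@@H]1COC(C)(C)O1)[C@H](OB1OC(C)(C)C(C)(C)O1)C[C@@H](C)CC/C=C(/C(=O)OC)I
F8 | step 7 | 6-epimer of lactone acetonide 13 (6R,7S,8R,10S) | C=C1C(=O)O[C@H](C[C@@H](C)CC/C=C(/C(=O)OC)I)[C@H]1[C@@H]2COC(C)(C)O2
F9 | step 7 | 6-epimer of diol 14 | C=C1C(=O)O[C@H](C[C@@H](C)CC/C=C(/C(=O)OC)I)[C@H]1[C@@H](O)CO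
F10 | step 7 | 6-epimer of triethylsilyl ether 15 | C=C1C(=O)O[C@H](C[C@@H](C)CC/C=C(/C(=O)OC)I)[C@H]1[C@@H](O)CO[Si](CC)(CC)CC
F11 | step 3 | methyl (2E)-3-[(4S)-2,2-dimethyl-1,3-dioxolan-4-yl]-2-(tributylstannyl)prop-2-enoate | COC(=O)/C([Sn](CCCC)(CCCC)CCCC)=C\[C@H]1COC(C)(C)O1
F12 | step 3 | methyl (2E)-3-[(4S)-2,2-dimethyl-1,3-dioxolan-4-yl]-2-iodoprop-2-enoate | COC(=O)/C(I)=C\[C@H]1COC(C)(C)O1
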